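**Strategy.** The plan rests on closing the dihydrofuran ring (O1–C2–C3–C3a–C7a, benzofuran numbering) last, by a formal [3+2] union of an ortho-sulfinyl ethylarene with 3,4,5-trimethoxybenzaldehyde. It exploits that C3 is a benzylic CH(CH3) on C3a, next to the ether carbon C7a. A p-tolylsulfinyl group parked on C7a acidifies C3–H, relays its chirality to C3 and C2 during addition to the aldehyde, and then departs as sulfenate when the new alkoxide attacks C7a. One operation should therefore form C2–C3 and O1–C7a, set both stereocentres trans and remove the auxiliary. The precursor is an enantiopure diaryl sulfoxide that already carries the ethyl, methoxy and (E)-propenyl groups.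

Key step: step 5

Assumption: the sense of 1,4-induction in the lithiated ortho-sulfinyl ethylarene is taken from the chelate model (Li bridging C3 and the sulfinyl O, p-tolyl on the far face, methyl turned away from sulfur, electrophile entering on the lithium face), by which (R)-sulfur gives (R)-C3; if a model addition shows the opposite sense, the enantiomeric (S)-sulfinate is used with no other change.

Step 1
Reactants: 1 1-(2-bromo-4-methoxyphenyl)ethanone
Product: 3 2-bromo-1-ethyl-4-methoxybenzene, via 1-(2-bromo-4-methoxyphenyl)ethanol 2 (not isolated)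
Conditions: Et3SiH (2.5 equiv), TFA, 0 °C → rt
Reagents that add atoms: none
Why: Ionic hydrogenation: protonation of the aryl ketone and hydride transfer from the silane give carbinol 2, whose p-methoxy-stabilised benzylic cation is reduced again, so the carbonyl should go cleanly to CH2 while the aryl bromide and the methyl ether are untouched.

Step 2
Reactants: 3 2-bromo-1-ethyl-4-methoxybenzene
Product: 4 1-bromo-2-ethyl-4-iodo-5-methoxybenzene
Conditions: NIS (1.05 equiv), TFA (cat.), MeCN, rt → 50 °C, dark
Reagents that add atoms: N-iodosuccinimide, O=C1CCC(=O)N1I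
Why: Electrophilic aromatic iodination (SEAr) should occur at the only unhindered position ortho to the methoxy group (para is blocked by ethyl, the other ortho site is wedged between OMe and Br), which is also para to bromine.

Step 3
Reactants: 4 1-bromo-2-ethyl-4-iodo-5-methoxybenzene; 5 4,4,5,5-tetramethyl-2-[(E)-prop-1-en-1-yl]-1,3,2-dioxaborolane
Product: 6 1-bromo-2-ethyl-5-methoxy-4-[(E)-prop-1-en-1-yl]benzene
Conditions: Pd(PPh3)4 (3 mol%), K2CO3, 1,4-dioxane/H2O, 70 °C
Reagents that add atoms: none
Why: Suzuki–Miyaura coupling: oxidative addition into the C–I bond is much faster than into the hindered, electron-rich C–Br bond, and the alkenyl group is transferred with retention of its E geometry.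

Step 4
Reactants: 6 1-bromo-2-ethyl-5-methoxy-4-[(E)-prop-1-en-1-yl]benzene; 7 (1S,2R,5S)-menthyl (R)-4-methylbenzenesulfinate
Product: 9 1-ethyl-4-methoxy-2-[(R)-(4-methylphenyl)sulfinyl]-5-[(E)-prop-1-en-1-yl]benzene, via arylmagnesium bromide 8 (not isolated)
Conditions: Mg turnings (I2 cat.), THF, 50 °C; then added to 7, THF/toluene, −40 → 0 °C; aq NH4Cl
Reagents that add atoms: none
Why: Andersen sulfoxide synthesis: the aryl Grignard 8 displaces mentholate from sulfur with inversion, which sets the sulfur stereocentre from the reagent and, because the new aryl group outranks p-tolyl, carries the (R) descriptor of the sulfinate into the (R)-sulfoxide.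

Step 5
Reactants: 9 1-ethyl-4-methoxy-2-[(R)-(4-methylphenyl)sulfinyl]-5-[(E)-prop-1-en-1-yl]benzene; 10 3,4,5-trimethoxybenzaldehyde
Product: 13 (2R,3R)-6-methoxy-3-methyl-5-[(E)-prop-1-en-1-yl]-2-(3,4,5-trimethoxyphenyl)-2,3-dihydro-1-benzofuran, via benzylic lithium 11 (not isolated), via lithium alkoxide 12 (not isolated)
Conditions: LDA (1.15 equiv), THF, −78 °C; 10 (1.2 equiv), −78 °C; then DMPU, −78 → 45 °C; aq NH4Cl
Reagents that add atoms: none
Why: Proposed new method: LDA should remove a C3–H (lateral lithiation assisted by the ortho sulfinyl oxygen) to give benzyllithium 11, which adds to the lithium-bound aldehyde to form C2–C3, and the resulting alkoxide 12 should then attack the ipso carbon C7a and expel p-toluenesulfenate (addition–elimination through a σ-complex, or ligand coupling through an alkoxysulfurane), forming O1–C7a. The closest known reaction types are the tandem addition of ortho-sulfinyl benzyl carbanions to imines with intramolecular SNAr displacement of the sulfinyl group by the amide nitrogen (indoline formation) and the intramolecular SNAr etherification of unactivated aryl fluorides by alkoxides; new here is the oxygen nucleophile born from an aldehyde on an electron-rich ring. The dihydrofuran ring closes in the 5-exo-trig mode at an aromatic carbon. C3 (R) is controlled by 1,4-induction from (R)-sulfur: lithium bridges C3 and the sulfinyl oxygen, the p-tolyl group covers the opposite face and the methyl group turns away from sulfur, so the aldehyde enters on the lithium face; C2 (R) is controlled by the compact lithium-bridged transition state that keeps the trimethoxyphenyl group anti to the arene, and closure with retention at both centres then places the 2-aryl and 3-methyl groups trans. The step needs benzylic rather than C7, tolyl-methyl or propenyl-methyl deprotonation, which the kinetic preference of LDA for sulfinyl-assisted lateral lithiation at −78 °C should secure, and attack of the alkoxide at carbon in a five-membered transition state, which the electron-withdrawing nucleofuge, the charge-delocalising para propenyl group and the polar co-solvent should favour. Should a minor C2-epimeric alkoxide form, its reversion to 11 and the aldehyde on warming would let the faster closure to the trans ring drain it.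

**Compound list**

1 | 1-(2-bromo-4-methoxyphenyl)ethanone | CC(=O)c1ccc(OC)cc1Br | starting material
2 | 1-(2-bromo-4-methoxyphenyl)ethanol (racemic, transient) | CC(O)c1ccc(OC)cc1Br | intermediate
3 | 2-bromo-1-ethyl-4-methoxybenzene | CCc1ccc(OC)cc1Br | intermediate
4 | 1-bromo-2-ethyl-4-iodo-5-methoxybenzene | CCc1cc(I)c(OC)cc1Br | intermediate
5 | 4,4,5,5-tetramethyl-2-[(E)-prop-1-en-1-yl]-1,3,2-dioxaborolane | C/C=C/B1OC(C)(C)C(C)(C)O1 | starting material
6 | 1-bromo-2-ethyl-5-methoxy-4-[(E)-prop-1-en-1-yl]benzene | C/C=C/c1cc(CC)c(Br)cc1OC | intermediate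
7 | (1S,2R,5S)-menthyl (R)-4-methylbenzenesulfinate [(+)-menthyl (R)-p-toluenesulfinate] | CC(C)[C@H]1CC[C@H](C)C[C@@H]1O[S@@](=O)c1ccc(C)cc1 | starting material
8 | {2-ethyl-5-methoxy-4-[(E)-prop-1-en-1-yl]phenyl}magnesium bromide | C/C=C/c1cc(CC)c([Mg]Br)cc1OC | intermediate
9 | 1-ethyl-4-methoxy-2-[(R)-(4-methylphenyl)sulfinyl]-5-[(E)-prop-1-en-1-yl]benzene | C/C=C/c1cc(CC)c(cc1OC)[S@](=O)c1ccc(C)cc1 | intermediate
10 | 3,4,5-trimethoxybenzaldehyde | COc1cc(C=O)cc(OC)c1OC | starting material
11 | 1-{4-methoxy-5-[(E)-prop-1-en-1-yl]-2-[(R)-(4-methylphenyl)sulfinyl]phenyl}ethyllithium | C/C=C/c1cc(C(C)[Li])c(cc1OC)[S@](=O)c1ccc(C)cc1 | intermediate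
12 | lithium (1R,2R)-2-{4-methoxy-5-[(E)-prop-1-en-1-yl]-2-[(R)-(4-methylphenyl)sulfinyl]phenyl}-1-(3,4,5-trimethoxyphenyl)propan-1-olate | C/C=C/c1cc([C@@H](C)[C@@H]([O-])c2cc(OC)c(OC)c(OC)c2)c(cc1OC)[S@](=O)c1ccc(C)cc1.[Li+] | intermediate
13 | (2R,3R)-6-methoxy-3-methyl-5-[(E)-prop-1-en-1-yl]-2-(3,4,5-trimethoxyphenyl)-2,3-dihydro-1-benzofuran (trans) | C/C=C/c1cc2c(cc1OC)O[C@@H](c1cc(OC)c(OC)c(OC)c1)[C@@H]2C | target

**Total step count:** 5. **Longest linear sequence:** 5 steps (1 → 13).

**Steps most likely to fail**

1. Step 5 (Proposed new method). The alkoxide may fail to displace the sulfinyl group on the electron-rich ring, so that the open-chain adduct accumulates. Deprotonation may also stray to C7, and the aldehyde face may be incompletely discriminated. The fallback uses known reactions and runs from 9 to 13. The addition is carried out and quenched at −78 °C to give the hydroxy sulfoxide (1R,2R)-2-{4-methoxy-5-[(E)-prop-1-en-1-yl]-2-[(R)-(4-methylphenyl)sulfinyl]phenyl}-1-(3,4,5-trimethoxyphenyl)propan-1-ol F1, which is freed from any C2 epimer by chromatography. Sulfoxide–lithium exchange (n-BuLi, 2.2 equiv, THF, −78 °C) followed by an iodine quench should give the iodo alcohol (1R,2R)-2-{2-iodo-4-methoxy-5-[(E)-prop-1-en-1-yl]phenyl}-1-(3,4,5-trimethoxyphenyl)propan-1-ol F2. A copper-catalysed intramolecular Ullmann etherification (CuI, 1,10-phenanthroline, Cs2CO3, toluene, 110 °C) then closes O1–C7a with retention at C2 and C3 and returns to 13.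

2. Step 4. Magnesium insertion into the hindered, electron-rich bromide may be slow, and excess Grignard reagent may attack the sulfoxide already formed (aryl exchange at sulfur), eroding enantiopurity. The fallback runs from 6 directly to 9 by palladium-catalysed enantioselective arylation of p-toluenesulfenate. The sulfenate is released in situ from tert-butyl 3-(p-tolylsulfinyl)propanoate with Cs2CO3 (Pd2(dba)3, Josiphos-type ligand, toluene, 80 °C), and the product is recrystallised to enantiopurity. No organomagnesium is involved and no further compound arises (F0).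

3. Step 3. Oxidative addition may also occur at the C–Br bond (double coupling), and Pd–H-mediated isomerisation may erode the alkene geometry. The fallback runs from 3 to 6 and bypasses 4. Friedel–Crafts propionylation (EtCOCl, SnCl4, CH2Cl2, 0 °C) at the same methoxy-activated position should give 1-(4-bromo-5-ethyl-2-methoxyphenyl)propan-1-one F3. Reduction with NaBH4 (MeOH, 0 °C) gives 1-(4-bromo-5-ethyl-2-methoxyphenyl)propan-1-ol F4. Brief acid-catalysed dehydration (p-TsOH cat., toluene, Dean–Stark) should give the thermodynamically favoured (E)-alkene 6.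

**Further compounds**

F1 | step 5 | (1R,2R)-2-{4-methoxy-5-[(E)-prop-1-en-1-yl]-2-[(R)-(4-methylphenyl)sulfinyl]phenyl}-1-(3,4,5-trimethoxyphenyl)propan-1-ol | C/C=C/c1cc([C@@H](C)[C@@H](O)c2cc(OC)c(OC)c(OC)c2)c(cc1OC)[S@](=O)c1ccc(C)cc1
F2 | step 5 | (1R,2R)-2-{2-iodo-4-methoxy-5-[(E)-prop-1-en-1-yl]phenyl}-1-(3,4,5-trimethoxyphenyl)propan-1-ol | C/C=C/c1cc([C@@H](C)[C@@H](O)c2cc(OC)c(OC)c(OC)c2)c(I)cc1OC
F0 | step 4 | none | none
F3 | step 3 | 1-(4-bromo-5-ethyl-2-methoxyphenyl)propan-1-one | CCC(=O)c1cc(CC)c(Br)cc1OC
F4 | step 3 | 1-(4-bromo-5-ethyl-2-methoxyphenyl)propan-1-ol | CCC(O)c1cc(CC)c(Br)cc1OC
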